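All runs were generated by integration for an exercise; the scatter is artificial.

| flask | substrate | reagent | remark | time |
|---|---|---|---|---|
| violet | 13 mM (fed, over 6.0 h) | 1.8 equiv | run made earlier; the fed solution adds 1.0 times the starting volume |  |
| ochre | 30 mM (fed, over 6.0 h) | 1.8 equiv | run made earlier; the fed solution adds 1.0 times the starting volume |  |
| blue | 20 mM (fed, over 6.0 h) | 2.7 equiv | run made earlier; the fed solution adds 1.0 times the starting volume |  |
| north | 20 mM (fed, over 6.0 h) | 1.80 equiv | the fed solution adds 1.0 times the starting volume | 25 h |
| north-west | 20 mM | 1.80 equiv | everything together at the start, the whole solution of substrate included, so that from the start the volume is larger by 1.0 times the starting volume | 6.0 h |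

- violet (time / h: mono adduct / %): 2.50: 3.2; 6.00: 9.5; 12.0: 13.4; 30.0: 7.7
- ochre (time / h: mono adduct / %): 4.00: 8.5; 10.0: 15.8; 20.0: 9.3; 30.0: 5.3
- blue (time / h: mono adduct / %): 8.00: 17.1; 15.0: 11.7; 25.0: 6.9; 30.0: 5.3

(readings scatter by 0.5 percentage points)

- every charge counts on the volume at the start, and the solution that is fed holds the whole dose
- the analysis behind the earlier runs scatters by 0.5 percentage points, standard deviation
- percentages count the whole charge, also what has not yet gone in

- the flask that ends with the higher amount of mono adduct, in percent of the substrate charged, or "neither" when 2 percentage points or less lies between them (north / north-west / neither)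
- final mono adduct, as a percentage of the substrate charged, in north
- final mono adduct, as a percentage of the substrate charged, in north-west

Hours after the feed has ended, the mono adduct in blue and ochre falls by a steady fraction per hour. Violet has one falling interval, which begins at its highest reading, and averages 0.0308 /h over it on a reagent charge of 23.4 mM, while blue falls at 0.0528 /h on 54.0 mM. Ochre has the same [reagent] as charged from a different substrate charge and reads the same as blue at 30.0 h, so the percentage curve follows the reagent charge per starting volume.

North, charged with 36.0 mM, therefore gets a tail rate, an empirical fractional fall per hour taken on a straight line between those two charges, of 0.0398 /h. The reading interpolated for north at 15.0 h is 12.0%, and the tail rate carries it to 8.06% at 25 h.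

A second way treats charge times hours as the clock. North's exposure is reached in blue at 16.7 h, where blue stands near 10.7%. The two ways part, and the exposure clock is the one that cheats: violet at 30.0 h has had less exposure than blue at 15.0 h, yet holds less adduct. The line through the tail rates also reads 0.0140 /h at zero charge, a reading that carries the scatter, so plain hours count as well.

North-west is reckoned differently, since violet is still rising at 6.0 h. Its substrate has been present throughout, whereas a fed flask's has been present on average for half that time. My estimate for north-west therefore lies midway between violet's 9.5% and blue's 17.1%, the highest reading: 13.3%. That favours north-west by 5.2 percentage points, beyond the margin.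

The forecast gave 8.2% for north and 12% for north-west, hence north-west, holding that “the rate follows reagent concentration, not equivalents or substrate level”.

The flasks end at 8.72% in north and 15.9% in north-west, so the answer is north-west.

    mono adduct → over-reaction product (k = 0.0280 /h)
    substrate + reagent ⇌ mono adduct (K = 42.0 /M, k = 4.40 /M/h)
    reagent + other mono adduct → bis adduct (k = 0.640 /M/h)
    reagent + mono adduct → bis adduct (k = 6.70 /M/h)
    2 substrate → homo dimer (k = 3.10 × 10⁻⁴ /M/h)
    substrate + reagent → other mono adduct (k = 1.80 /M/h)

North-west is stopped at 6.00 h with 15.9% of mono adduct, and north, read later at 12.5 h, holds 14.5% and goes on losing adduct. At 25.0 h in north, mono adduct goes to bis adduct 2.1 times as fast as to over-reaction product, so the tail holds both a reagent route and a reagent-free route. Started from north's value at 12.5 h, the tail rate gives 8.78% at 25 h, against 8.72%.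

For the neighbour read from north at 15 h, the tail rate run backwards from 8.72% gives 13.0%. The computed value there is 13.3%.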